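## Retrosynthetic overview
1. The enal CHO comes from CO on a ring enol triflate. The second CHO is carried as a dimethyl acetal. The CH2OAc/OH pair comes from reduction of a cis-fused γ-lactone, which also fixes the side-chain methine.
2. The (E)-cyclononenone comes from an oxidative Grob-type fragmentation of a cis-hydrindanol γ-stannane. This cuts the five/six fusion bond, so the ring grows from five to nine atoms. Sn cis to CH3 encodes the E geometry.
3. The hydrindanol comes from an amine-catalysed Mukaiyama–Michael/aldol cascade of a 4-oxo-enal with a silyl ketene acetal. The cascade forms the six-membered ring and two stereocentres.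
4. The 4-oxo-enal comes from oxidative opening of a furan. The stannyl ketone comes from Bu3SnLi addition to 2-methylcyclopentenone followed by furfurylation.
5. Ring order: five-membered ring (bought), then six-membered ring (cascade), then γ-lactone, then nine-membered ring by cleavage of the fusion bond.

**Locants:** bicyclic compounds use indane numbering (C1–C3, C3a, C4–C7, C7a). In nine-membered compounds C1 bears the side chain, C2 the oxygen, C4 the methyl group, and C8 and C9 the one-carbon groups. Cα is the side-chain methine.

**Assumption 1:** the ring-flip (planar-chiral) conformers of the E-cyclononene, which the SMILES does not encode, are taken to interconvert at room temperature.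

**Assumption 2:** compounds 8–10 are racemic, and the drawn enantiomer is the one carried on. Absolute configuration enters in step 6, where at most half of racemic 10 can give 12. The sense of induction is assumed to follow other β-additions with this catalyst family, and the antipodal catalyst is equally available.

## Route

Step 1
Reactants: 1 methyl 4-bromobutanoate; 2 (2-methylprop-1-en-1-yl)magnesium bromide
Product: 3 methyl 6-methylhept-5-enoate
Conditions: Fe(acac)3 (5 mol %), TMEDA (10 mol %), HMTA (5 mol %), THF, 0 °C, slow addition of 2
Reagents that add atoms: none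
Why: Iron-catalysed Kumada-type sp3–sp2 cross-coupling of a primary alkyl bromide with an alkenyl Grignard reagent outruns attack on the ester and gives the whole side-chain acid skeleton; no stereocentre is formed.

Step 2
Reactants: 3 methyl 6-methylhept-5-enoate
Product: 4 tert-butyl[(1-methoxy-6-methylhepta-1,5-dien-1-yl)oxy]dimethylsilane (E/Z mixture)
Conditions: LiN(i-Pr)2, THF/DMPU, −78 °C; TBSCl, −78 → 23 °C
Reagents that add atoms: tert-butyldimethylsilyl chloride, CC(C)(C)[Si](C)(C)Cl
Why: Kinetic ester enolisation and O-silylation give the silyl ketene acetal, and its geometry does not matter because Cα is equilibrated in step 7.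

Step 3
Reactants: 5 furfuryl alcohol
Product: 6 2-(bromomethyl)furan (kept as a cold Et2O solution over K2CO3 and used the same day)
Conditions: PBr3 (0.4 equiv), Et2O, 0 °C
Reagents that add atoms: phosphorus tribromide, BrP(Br)Br
Why: SN2 bromination of an activated primary alcohol through its phosphite ester; no stereocentre is formed.

Step 4
Reactants: 7 2-methylcyclopent-2-en-1-one; 6 2-(bromomethyl)furan
Product: 9 rac-2-(furan-2-ylmethyl)-2-methyl-3-(tributylstannyl)cyclopentan-1-one (Sn cis to CH3 and trans to CH2-furyl), via stannyl enolate 8 (not isolated)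
Conditions: Bu3SnH, LiN(i-Pr)2, THF, 0 °C (gives Bu3SnLi); 7, −78 °C; DMPU, 6 in Et2O, −78 → −30 °C
Reagents that add atoms: tributyltin hydride, CCCC[SnH](CCCC)CCCC
Why: Conjugate addition of the stannyl anion followed by enolate alkylation (three-component coupling) brings the electrophile in anti to the bulky stannyl group, so the quaternary centre forms with the chain trans and CH3 cis to tin.

Step 5
Reactants: 9 rac-stannyl furfuryl ketone
Product: 10 rac-(E)-5-[1-methyl-2-oxo-5-(tributylstannyl)cyclopentyl]-4-oxopent-2-enal (relative configuration unchanged)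
Conditions: NBS (1.0 equiv), NaHCO3, acetone/H2O 10:1, −20 °C; then pyridine, 23 °C
Reagents that add atoms: water, O
Why: Oxidative ring opening of a 2-alkylfuran (bromination, hydration, ring cleavage) gives the 4-oxo-2-enal and pyridine isomerises Z to E; the furan is far more nucleophilic than the tetraalkylstannane and no stereocentre is touched.

Step 6
Reactants: 10 rac-4-oxo-enal; 4 silyl ketene acetal
Product: 12 methyl 2-[4-(dimethoxymethyl)-3a-hydroxy-7a-methyl-6-oxo-1-(tributylstannyl)octahydro-1H-inden-5-yl]-6-methylhept-5-enoate (cis-fused; 3a-OH, 7a-CH3, 1-Sn and 4-CH(OMe)2 on one face, 5-side chain on the other; Cα epimers; single enantiomer series), via hydroxy aldehyde 11 (not isolated)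
Conditions: (2R,5R)-5-benzyl-2-tert-butyl-3-methylimidazolidin-4-one·CF3CO2H (20 mol %), 4 (1.5 equiv), CH2Cl2/H2O, −60 °C, then 23 °C; then HC(OMe)3, MeOH, 0 °C; chromatography
Reagents that add atoms: trimethyl orthoformate, COC(OC)OC
Why: Proposed new method: the chiral imidazolidinone first activates 10 as its iminium ion, so that 4 attacks C5 (β to the iminium, not β to the ketone) on the face left open by the benzyl and tert-butyl groups, and the enamine released by this Mukaiyama–Michael step then adds in a 6-enolexo aldol reaction to the ring ketone on the face that carries the tether (cis-hydrindane, formyl group equatorial and trans to the C5 substituent after enamine equilibration), which in one flask makes two C–C bonds, the six-membered ring and the C4/C5 stereocentres; the closest known reaction types are iminium-catalysed Mukaiyama–Michael additions to enals, amine-catalysed enolexo aldolisations and iminium–enamine cascade catalysis, but their merger on a ketone acceptor is not known, and the diastereomer that arises from ent-10 is removed by chromatography once the aldehyde is trapped as its acetal.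

Step 7
Reactants: 12 hydrindanone ester acetal
Product: 14 tricyclic γ-lactone (6-O joined to the Cα carboxyl; 6-O and the 5-substituent cis, on the face opposite to 7a-CH3; homoprenyl group on the convex face of the lactone), via lactone epimer mixture 13 (not isolated)
Conditions: LiBH(s-Bu)3 (2.2 equiv), THF, −78 → 0 °C; H2O; crude product with DBU (0.5 equiv), PhMe, 80 °C
Reagents that add atoms: none
Why: Diastereoselective ketone reduction with a bulky borohydride (equatorial attack, since the axial face is blocked by axial C1) gives the axial C6 alkoxide cis to the side chain, which lactonises, and base epimerisation then moves the homoprenyl group to the convex face of the cis-fused lactone, which is the Cα configuration of the target.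

Step 8
Reactants: 14 γ-hydroxystannane lactone
Product: 15 (E)-cyclononenone lactone (C8 ketone, C4=C5 E-alkene, C9 dimethyl acetal, C1/C2 cis-fused γ-lactone)
Conditions: Pb(OAc)4 (1.2 equiv), PhH, 60 °C
Reagents that add atoms: none
Why: Oxidative Grob-type fragmentation of a γ-hydroxystannane (four-atom ring expansion, five to nine): the tertiary alkoxide bound to tetravalent lead leaves with reduction to divalent lead while the C1–Sn bond, antiperiplanar to the C3a–C7a fusion bond in the chair with axial C1, supplies the electrons, so the fusion bond breaks in a concerted polar, non-pericyclic step and Sn cis to CH3 becomes the E-trisubstituted alkene.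

Step 9
Reactants: 15 cyclononenone lactone
Product: 16 C8 enol triflate (C7=C8, ring-cis) of the lactone acetal
Conditions: KN(SiMe3)2 (1.05 equiv), THF, −78 °C; PhNTf2, −78 → −20 °C
Reagents that add atoms: N-phenylbis(trifluoromethanesulfonimide), O=S(=O)(N(c1ccccc1)S(=O)(=O)C(F)(F)F)C(F)(F)F
Why: Kinetic deprotonation takes the unhindered C7 methylene rather than the C9 methine or the less acidic lactone α-H, and O-triflation fixes the ring-cis enolate, the only geometry a nine-membered ring that already holds an E-alkene can bear.

Step 10
Reactants: 16 enol triflate lactone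
Product: 17 diol (primary CH2OH on Cα, secondary OH at C2; triflate and acetal intact)
Conditions: LiBH4, MeOH (1 equiv), Et2O/THF, 0 → 23 °C
Reagents that add atoms: none
Why: Chemoselective borohydride reduction of the lactone opens it to the 1,4-diol without touching the enol triflate, acetal or alkenes; no stereocentre changes.

Step 11
Reactants: 17 diol
Product: 18 primary monoacetate (C2-OH free)
Conditions: Ac2O (1.05 equiv), pyridine, CH2Cl2, −20 °C
Reagents that add atoms: acetic anhydride, CC(=O)OC(C)=O
Why: Selective acylation favours the primary alcohol over the hindered secondary ring alcohol.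

Step 12
Reactants: 18 acetate enol triflate
Product: 19 C8 enal, C9 dimethyl acetal
Conditions: Pd(PPh3)4 (5 mol %), LiCl, CO (1 atm), Bu3SnH (slow addition), THF, 50 °C
Reagents that add atoms: carbon monoxide, [C-]#[O+]
Why: Palladium-catalysed reductive carbonylation (formylation) runs by oxidative addition to zerovalent palladium, CO insertion and hydride transfer from tin, and it replaces OTf by CHO with retention of the alkene geometry.

Step 13
Reactants: 19 enal acetal
Product: 20 (2S)-2-[(1R,2S,4E,7E,9R)-8,9-diformyl-2-hydroxy-4-methylcyclonona-4,7-dien-1-yl]-6-methylhept-5-en-1-yl acetate (target)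
Conditions: PPTS (0.2 equiv), acetone/H2O 9:1, 35 °C
Reagents that add atoms: water, O
Why: Mild acid-catalysed acetal hydrolysis frees the second aldehyde under conditions too weak to epimerise C9, shift the enal double bond or cleave the acetate.

## Compound list
1 | methyl 4-bromobutanoate | COC(=O)CCCBr | starting material
2 | (2-methylprop-1-en-1-yl)magnesium bromide | CC(C)=C[Mg]Br | starting material
3 | methyl 6-methylhept-5-enoate | COC(=O)CCCC=C(C)C | intermediate
4 | silyl ketene acetal of 3 (E/Z mixture) | COC(O[Si](C)(C)C(C)(C)C)=CCCC=C(C)C | intermediate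
5 | furfuryl alcohol | OCc1ccco1 | starting material
6 | 2-(bromomethyl)furan | BrCc1ccco1 | intermediate
7 | 2-methylcyclopent-2-en-1-one | CC1=CCCC1=O | starting material
8 | lithium 2-methyl-3-(tributylstannyl)cyclopent-1-en-1-olate (racemic, not isolated) | [Li+].[O-]C1=C(C)[C@H]([Sn](CCCC)(CCCC)CCCC)CC1 | intermediate
9 | rac-2-(furan-2-ylmethyl)-2-methyl-3-(tributylstannyl)cyclopentan-1-one | o1cccc1C[C@@]2(C)[C@H]([Sn](CCCC)(CCCC)CCCC)CCC2=O | intermediate
10 | rac-(E)-5-[1-methyl-2-oxo-5-(tributylstannyl)cyclopentyl]-4-oxopent-2-enal | O=C/C=C/C(=O)C[C@@]1(C)[C@H]([Sn](CCCC)(CCCC)CCCC)CCC1=O | intermediate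
11 | hydrindanone hydroxy aldehyde (Cα epimers, not isolated) | COC(=O)C(CCC=C(C)C)[C@H]1C(=O)C[C@@]2(C)[C@H]([Sn](CCCC)(CCCC)CCCC)CC[C@@]2(O)[C@@H]1C=O | intermediate
12 | hydrindanone dimethyl acetal (Cα epimers) | COC(=O)C(CCC=C(C)C)[C@H]1C(=O)C[C@@]2(C)[C@H]([Sn](CCCC)(CCCC)CCCC)CC[C@@]2(O)[C@@H]1C(OC)OC | intermediate
13 | tricyclic lactone, Cα epimer mixture (not isolated) | O=C1C(CCC=C(C)C)[C@H]2[C@@H](O1)C[C@@]3(C)[C@H]([Sn](CCCC)(CCCC)CCCC)CC[C@@]3(O)[C@@H]2C(OC)OC | intermediate
14 | tricyclic γ-hydroxystannane lactone | O=C1[C@@H](CCC=C(C)C)[C@H]2[C@@H](O1)C[C@@]3(C)[C@H]([Sn](CCCC)(CCCC)CCCC)CC[C@@]3(O)[C@@H]2C(OC)OC | intermediate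
15 | (E)-cyclononenone lactone acetal | O=C1[C@@H](CCC=C(C)C)[C@H]2[C@@H](O1)C/C(C)=C/CCC(=O)[C@@H]2C(OC)OC | intermediate
16 | enol triflate lactone acetal | O=C1[C@@H](CCC=C(C)C)[C@H]2[C@@H](O1)C/C(C)=C/C/C=C(/OS(=O)(=O)C(F)(F)F)[C@@H]2C(OC)OC | intermediate
17 | enol triflate diol | OC[C@@H](CCC=C(C)C)[C@H]1[C@@H](O)C/C(C)=C/C/C=C(/OS(=O)(=O)C(F)(F)F)[C@@H]1C(OC)OC | intermediate
18 | enol triflate monoacetate | CC(=O)OC[C@@H](CCC=C(C)C)[C@H]1[C@@H](O)C/C(C)=C/C/C=C(/OS(=O)(=O)C(F)(F)F)[C@@H]1C(OC)OC | intermediate
19 | enal dimethyl acetal | CC(=O)OC[C@@H](CCC=C(C)C)[C@H]1[C@@H](O)C/C(C)=C/C/C=C(/C=O)[C@@H]1C(OC)OC | intermediate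
20 | CNP0284729.1 | CC(=O)OC[C@@H](CCC=C(C)C)[C@H]1[C@@H](O)C/C(C)=C/C/C=C(/C=O)[C@@H]1C=O | target

## Step count and risks
Total steps: 13. Longest linear sequence: 11 (steps 3–13, from furfuryl alcohol).

**Step 6 (the new cascade).** The enamine may fail to close onto the hindered ketone, or the open 1,4-keto aldehyde may be lost. The fallback sets out from 10 and 4 and separates the two bond formations into known reactions.
- Run only the established amine-catalysed Mukaiyama–Michael addition (same salt, −60 °C, aqueous quench) and isolate the open-chain keto aldehyde F1.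
- Close the ring in a separate proline-catalysed 6-enolexo aldolisation (matched enantiomer, CH2Cl2/DMSO, 23 °C) to hydroxy aldehyde 11.
- Acetalise 11 with HC(OMe)3/PPTS. The route is rejoined at 12.

**Step 8 (ring expansion).** Lead tetraacetate may attack the acetal or the alkenes, or cleave another bond next to the carbinol. The fallback sets out from 14 and replaces the polar lead-mediated heterolysis by an alkoxy-radical route (PhI(OAc)2, I2, cyclohexane, visible light, 25 °C). The hypoiodite gives the C3a alkoxy radical, and β-scission of C3a–C7a gives a tertiary radical β to tin that expels Bu3Sn•. The route is rejoined at 15 and no new compound is made.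

**Step 12 (formylation with a free hydroxyl group).** Direct hydride reduction of the triflate, or capture of the acyl-palladium species by the C2-OH, may compete. The fallback sets out from 18 and installs the carbon at the alcohol level by Stille coupling with Bu3SnCH2OH (Pd(PPh3)4, LiCl, THF, 60 °C), which gives the allylic alcohol F2. MnO2 (CH2Cl2, 23 °C) then oxidises only the allylic alcohol, and the route is rejoined at 19.

## Further compounds
F1 | step 6 | methyl 2-{(E-derived) 1-formyl-4-[1-methyl-2-oxo-5-(tributylstannyl)cyclopentyl]-3-oxobutan-2-yl}-6-methylhept-5-enoate (open-chain Michael adduct, Cα epimers) | COC(=O)C(CCC=C(C)C)[C@H](CC=O)C(=O)C[C@@]1(C)[C@H]([Sn](CCCC)(CCCC)CCCC)CCC1=O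
F0 | step 8 | none | none
F2 | step 12 | C8 hydroxymethyl analogue of 19 (allylic alcohol) | CC(=O)OC[C@@H](CCC=C(C)C)[C@H]1[C@@H](O)C/C(C)=C/C/C=C(/CO)[C@@H]1C(OC)OC
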